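## Retrosynthetic overview

1. The (E)-stilbene C(sp2)–C(sp2) bond is cut last (Suzuki–Miyaura): an (E)-alkenyl pinacol boronate on C8 of the (2S)-flavan plus 2-iodo-3,5-dimethoxy-4-methylphenol (ring A).
2. The alkenyl boronate comes from (2S)-5,7-dimethoxyflavan-8-carbaldehyde by boron–Wittig olefination; ring A comes from 2,6-dimethoxytoluene by C–H borylation/oxidation, then iodination.
3. Key disconnection: the O1–C2 bond of the pyran ring, made by an enantioselective cobalt-hydride hydroalkoxylation of 3-cinnamyl-2-hydroxy-4,6-dimethoxybenzaldehyde. This step forms the C–O bond and sets the only stereocentre (2S).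
4. That aldehyde comes from 3,5-dimethoxyphenol and cinnamyl alcohol (ortho-cinnamylation, then ortho-formylation at the one remaining ortho carbon).
5. Ring order: both benzene rings are bought; the pyran ring is the only ring built (step 3). No protecting groups.

Assumption: 3,5-dimethoxy-4-methylphenol is not treated as a cheap catalogue chemical and is made in one pot from 2,6-dimethoxytoluene.

## Route

Step 1
Reactants: 1 3,5-dimethoxyphenol; 2 (E)-cinnamyl alcohol
Product: 3 3,5-dimethoxy-2-[(2E)-3-phenylprop-2-en-1-yl]phenol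
Conditions: acidic Al2O3, 1 (2 equiv, excess recovered), ClCH2CH2Cl, reflux
Reagents that add atoms: none
Why: Alumina-templated ortho-selective Friedel–Crafts allylation, in which the surface-bound phenol is attacked at C2 (C2 and C6 are equivalent) by the activated cinnamyl alcohol at its unsubstituted terminus, giving the linear E-cinnamyl phenol with water as the only by-product.

Step 2
Reactants: 3 3,5-dimethoxy-2-[(2E)-3-phenylprop-2-en-1-yl]phenol
Product: 5 2-hydroxy-4,6-dimethoxy-3-[(2E)-3-phenylprop-2-en-1-yl]benzaldehyde, via salicyl alcohol magnesium alkoxide 4 (not isolated)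
Conditions: MgCl2 (2 equiv), Et3N (4 equiv), (CH2O)n (6 equiv), MeCN, reflux; cold 1 M HCl
Reagents that add atoms: formaldehyde (from paraformaldehyde), C=O
Why: Casnati–Skattebøl magnesium-mediated ortho-formylation, in which the magnesium phenoxide delivers formaldehyde only to the single free ortho carbon (C6) and a second formaldehyde oxidises alkoxide 4 by Oppenauer-type hydride transfer, leaving the para position and the alkene untouched.

Step 3
Reactants: 5 2-hydroxy-4,6-dimethoxy-3-[(2E)-3-phenylprop-2-en-1-yl]benzaldehyde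
Product: 6 (2S)-5,7-dimethoxy-2-phenyl-3,4-dihydro-2H-chromene-8-carbaldehyde
Conditions: chiral Co(II)–salen (5 mol%; 1,2-diphenylethylenediamine backbone, 3,3'-bis(3,5-di-tert-butylphenyl)salicylidene arms, antipode chosen to give 2S), N-fluoro-2,4,6-trimethylpyridinium triflate (1.3 equiv), (Me2SiH)2O (1.3 equiv), PhCF3, −20 to 0 °C; aq NaHCO3
Reagents that add atoms: none
Why: Proposed new method: enantioselective Markovnikov 6-endo hydroalkoxylation of a β-alkylstyrene by a phenol under chiral Co(salen)–hydride catalysis (hydrogen-atom transfer/radical-polar crossover) – Co(III)–H, formed from Co(II), the N–F oxidant and the silane, transfers H• to the alkene carbon remote from phenyl to give the benzylic radical, which is captured as alkyl–Co(III) and oxidised to an electrophilic alkyl–Co(IV); the two diastereomeric benzylic organocobalt species equilibrate by Co–C homolysis and the phenol oxygen displaces cobalt in an SN2-like step inside the salen pocket, which forms the O1–C2 bond and fixes C2 as S, while the collidine-buffered non-acidic medium avoids racemisation of the benzylic ether and leaves the aldehyde alone; the closest known reaction is the Co(salen)-catalysed HAT-initiated hydroalkoxylation of terminal alkenols to 2-methyl cyclic ethers (racemic and enantioselective), not yet shown for internal styrenes, for a phenol closing a 2-arylchroman, or for a benzylic C–O stereocentre.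

Step 4
Reactants: 6 (2S)-5,7-dimethoxy-2-phenyl-3,4-dihydro-2H-chromene-8-carbaldehyde
Product: 7 2-[(E)-2-[(2S)-5,7-dimethoxy-2-phenyl-3,4-dihydro-2H-chromen-8-yl]ethenyl]-4,4,5,5-tetramethyl-1,3,2-dioxaborolane
Conditions: CH2(Bpin)2 (1.3 equiv), LiTMP (1.25 equiv), THF, 0 °C; then 6, −78 °C to rt; aq NH4Cl
Reagents that add atoms: bis(pinacolboryl)methane, CC1(C)OB(CB2OC(C)(C)C(C)(C)O2)OC1(C)C
Why: Boron–Wittig olefination, in which the α-diboryl carbanion adds to the non-enolisable aldehyde and syn B–O elimination gives the (E)-alkenyl boronate; the molecule has no free OH at this stage and the C2 stereocentre is not touched.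

Step 5
Reactants: 8 2,6-dimethoxytoluene
Product: 10 3,5-dimethoxy-4-methylphenol, via aryl pinacol boronate 9 (not isolated)
Conditions: [Ir(cod)OMe]2 (1 mol%), dtbpy (2 mol%), B2pin2 (1.0 equiv), THF, 80 °C; then aq Oxone, acetone, rt
Reagents that add atoms: potassium peroxymonosulfate (active part of Oxone; gives the O of 10), [K+].[O-]S(=O)(=O)OO; bis(pinacolato)diboron (gives the Bpin of intermediate 9 only), CC1(C)OB(B2OC(C)(C)C(C)(C)O2)OC1(C)C
Why: Sterically controlled iridium-catalysed aromatic C–H borylation at the only C–H with no ortho substituent (para to the methyl), followed in the same pot by ipso-oxidation of the C–B bond to the phenol.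

Step 6
Reactants: 10 3,5-dimethoxy-4-methylphenol
Product: 11 2-iodo-3,5-dimethoxy-4-methylphenol
Conditions: NIS (1.0 equiv), TsOH·H2O (10 mol%), MeCN, 0 °C, dark
Reagents that add atoms: N-iodosuccinimide, O=C1CCC(=O)N1I
Why: Electrophilic aromatic iodination, where the only two free ring positions are equivalent and ortho to OH, so one equivalent of NIS at 0 °C gives the single mono-iodide.

Step 7
Reactants: 7 2-[(E)-2-[(2S)-5,7-dimethoxy-2-phenyl-3,4-dihydro-2H-chromen-8-yl]ethenyl]-4,4,5,5-tetramethyl-1,3,2-dioxaborolane; 11 2-iodo-3,5-dimethoxy-4-methylphenol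
Product: 12 2-[(E)-2-[(2S)-5,7-dimethoxy-2-phenyl-3,4-dihydro-2H-chromen-8-yl]ethenyl]-3,5-dimethoxy-4-methylphenol (CNP0000264.1)
Conditions: Pd(OAc)2 (3 mol%), SPhos (6 mol%), K3PO4 (3 equiv), 1,4-dioxane/H2O 5:1, 70 °C, degassed
Reagents that add atoms: none
Why: Suzuki–Miyaura cross-coupling, which transfers the alkenyl group with retention of the E geometry, tolerates the free phenol and the hindered electron-rich aryl iodide with a biarylphosphine ligand, and does not touch the C2 benzylic ether stereocentre.

## Compound list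

1 | 3,5-dimethoxyphenol | COc1cc(O)cc(OC)c1 | starting material
2 | (E)-cinnamyl alcohol | OC/C=C/c1ccccc1 | starting material
3 | 3,5-dimethoxy-2-[(2E)-3-phenylprop-2-en-1-yl]phenol | COc1cc(O)c(C/C=C/c2ccccc2)c(OC)c1 | intermediate
4 | 2-(hydroxymethyl)-3,5-dimethoxy-6-[(2E)-3-phenylprop-2-en-1-yl]phenol (present as its magnesium alkoxide, not isolated) | COc1cc(OC)c(C/C=C/c2ccccc2)c(O)c1CO | intermediate
5 | 2-hydroxy-4,6-dimethoxy-3-[(2E)-3-phenylprop-2-en-1-yl]benzaldehyde | COc1cc(OC)c(C/C=C/c2ccccc2)c(O)c1C=O | intermediate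
6 | (2S)-5,7-dimethoxy-2-phenyl-3,4-dihydro-2H-chromene-8-carbaldehyde | O=Cc1c(OC)cc(OC)c2c1O[C@H](c1ccccc1)CC2 | intermediate
7 | 2-[(E)-2-[(2S)-5,7-dimethoxy-2-phenyl-3,4-dihydro-2H-chromen-8-yl]ethenyl]-4,4,5,5-tetramethyl-1,3,2-dioxaborolane | CC1(C)OB(/C=C/c2c(OC)cc(OC)c3c2O[C@H](c2ccccc2)CC3)OC1(C)C | intermediate
8 | 2,6-dimethoxytoluene (1,3-dimethoxy-2-methylbenzene) | COc1cccc(OC)c1C | starting material
9 | 2-(3,5-dimethoxy-4-methylphenyl)-4,4,5,5-tetramethyl-1,3,2-dioxaborolane (not isolated) | COc1cc(B2OC(C)(C)C(C)(C)O2)cc(OC)c1C | intermediate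
10 | 3,5-dimethoxy-4-methylphenol | COc1cc(O)cc(OC)c1C | intermediate
11 | 2-iodo-3,5-dimethoxy-4-methylphenol | COc1cc(O)c(I)c(OC)c1C | intermediate
12 | 2-[(E)-2-[(2S)-5,7-dimethoxy-2-phenyl-3,4-dihydro-2H-chromen-8-yl]ethenyl]-3,5-dimethoxy-4-methylphenol | COc1cc(O)c(/C=C/c2c(OC)cc(OC)c3c2O[C@H](c2ccccc2)CC3)c(OC)c1C | target

## Step count and risk

Total steps: 7 (6 if phenol 10 is bought). Longest linear sequence: 5 (steps 1, 2, 3, 4, 7); the ring-A branch is 2 steps (5, 6).

Steps most likely to fail:

Step 3 (the proposed new reaction; risks are low ee through a free benzylic cation, slow hydrogen-atom transfer to the internal alkene, or alkene reduction). The fallback uses known chemistry, sets out from 3 and comes back at 6. CuH-catalysed asymmetric hydroboration of the β-alkylstyrene in 3 (CuCl, NaOtBu, DTBM-SEGPHOS antipode giving R, pinacolborane 2.5 equiv, toluene, rt) gives the benzylic boronate with the phenol carried as its boryl ether, (R)-2-{3-[2,4-dimethoxy-6-(pinacolboryloxy)phenyl]-1-phenylpropyl}-4,4,5,5-tetramethyl-1,3,2-dioxaborolane F3. Oxidation in the same pot (NaBO3·4H2O, THF/H2O, retention) gives (1R)-3-(2-hydroxy-4,6-dimethoxyphenyl)-1-phenylpropan-1-ol F4. Magnesium-mediated ortho-formylation as in step 2 gives 2-hydroxy-3-[(3R)-3-hydroxy-3-phenylpropyl]-4,6-dimethoxybenzaldehyde F5. Intramolecular Mitsunobu etherification (PPh3, DIAD, THF, 0 °C) then closes the O1–C2 bond with inversion, R to S, to give 6.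

Step 1 (risks are attack at the para carbon, double cinnamylation, or acid-induced cyclisation of 3 to racemic flavan). The fallback sets out from 1 and 2 and comes back at 3. Alcohol 2 is converted with methyl chloroformate/pyridine into cinnamyl methyl carbonate F1. Iridium-catalysed branched-selective allylic etherification of the sodium salt of 1 ([Ir(cod)Cl]2/phosphoramidite, THF, 50 °C; ligand chirality irrelevant) gives 1,3-dimethoxy-5-[(1-phenylprop-2-en-1-yl)oxy]benzene F2. Thermal aromatic Claisen rearrangement (PhNEt2, 170 °C) moves the allyl unit only to the ortho carbon with allylic transposition and delivers (E)-configured 3, so the regiochemistry is fixed by the [3,3] shift and not by Friedel–Crafts selectivity.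

Step 4 (risks are sluggish addition of the bulky diboryl carbanion to the hindered, electron-rich aldehyde, or E/Z mixtures). The fallback sets out from 6 and 11 and comes back at 12, so it also replaces step 7. Wittig methylenation of 6 (Ph3PCH3Br, KOtBu, THF, 0 °C) gives (2S)-8-ethenyl-5,7-dimethoxy-2-phenyl-3,4-dihydro-2H-chromene F6. Mizoroki–Heck coupling of F6 with iodophenol 11 under Jeffery conditions (Pd(OAc)2, Bu4NCl, K2CO3, DMF, 80 °C) gives the (E)-stilbene 12 directly.

## Further compounds

F1 | step 1 | cinnamyl methyl carbonate | COC(=O)OC/C=C/c1ccccc1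
F2 | step 1 | 1,3-dimethoxy-5-[(1-phenylprop-2-en-1-yl)oxy]benzene (either enantiomer or racemate; stereocentre lost in the next step) | C=CC(Oc1cc(OC)cc(OC)c1)c1ccccc1
F3 | step 3 | (R)-2-{3-[2,4-dimethoxy-6-(pinacolboryloxy)phenyl]-1-phenylpropyl}-4,4,5,5-tetramethyl-1,3,2-dioxaborolane | COc1cc(OB2OC(C)(C)C(C)(C)O2)c(CC[C@@H](B2OC(C)(C)C(C)(C)O2)c2ccccc2)c(OC)c1
F4 | step 3 | (1R)-3-(2-hydroxy-4,6-dimethoxyphenyl)-1-phenylpropan-1-ol | COc1cc(O)c(CC[C@@H](O)c2ccccc2)c(OC)c1
F5 | step 3 | 2-hydroxy-3-[(3R)-3-hydroxy-3-phenylpropyl]-4,6-dimethoxybenzaldehyde | COc1cc(OC)c(CC[C@@H](O)c2ccccc2)c(O)c1C=O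
F6 | step 4 | (2S)-8-ethenyl-5,7-dimethoxy-2-phenyl-3,4-dihydro-2H-chromene | C=Cc1c(OC)cc(OC)c2c1O[C@H](c1ccccc1)CC2
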